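**Strategy.** Taking out the ring oxygen O1 of the butyrolactone leaves a 3-substituted cyclobutanone in which C3 and C5, the two CH2 arms on C4, are equivalent. A catalyst-controlled Baeyer–Villiger oxidation of this prochiral ketone, which already carries the complete trans-dihydrobenzofuran unit (rings C and D), inserts oxygen, forms the O1–C5 bond, expands the four-membered ring to the lactone and sets C4 in one operation. C3 is then benzylated trans with the bromide of ring B. Both phenylpropanoid units, the dihydrobenzofuran and the open anti-1,3-diol on ring B, come from one N-arylacetyl oxazolidinone and O-benzylvanillin by diastereodivergent aldol reactions.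

Key step: step 10

Notation: lactone atoms are O1, C2 (C=O), C3, C4, C5 (OCH2). Ring A is the guaiacyl ring on the open-chain carbinol carbon, ring B the phenol ring carrying the diol chain, ring C the benzo ring of the dihydrobenzofuran, ring D its 2-aryl group.

Assumption: the magnesium-catalysed anti-aldol of the (S)-4-benzyl imide is taken to react on the enolate face of the chelated enolate (as in alkylations of that auxiliary), and the ligand antipode for step 10 is fixed by a test run on 3-benzylcyclobutanone so that the 4R lactone results.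

**Route**

Step 1
Reactants: 1 5-bromo-2-hydroxy-3-methoxybenzaldehyde
Product: 2 5-bromo-3-methoxy-2-[(4-methoxybenzyl)oxy]benzaldehyde
Conditions: PMBCl, K2CO3, Bu4NI (cat.), DMF, 60 °C
Reagents that add atoms: 4-methoxybenzyl chloride (COc1ccc(CCl)cc1)
Why: Williamson ether synthesis on the phenoxide; the PMB ether is chosen because it can be removed by acid in the ring-C series and by hydrogenolysis in the ring-B series.

Step 2
Reactants: 2 5-bromo-3-methoxy-2-[(4-methoxybenzyl)oxy]benzaldehyde
Product: 3 1-{5-bromo-3-methoxy-2-[(4-methoxybenzyl)oxy]phenyl}-2,2,2-trichloroethan-1-ol (racemic)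
Conditions: CHCl3, DBU, 0 °C to rt
Reagents that add atoms: chloroform (ClC(Cl)Cl)
Why: base-promoted addition of the trichloromethyl anion to the aldehyde, the first stage of a Jocic-type homologation; the carbinol centre is racemic and disappears in step 3.

Step 3
Reactants: 3 1-{5-bromo-3-methoxy-2-[(4-methoxybenzyl)oxy]phenyl}-2,2,2-trichloroethan-1-ol
Product: 4 2-{5-bromo-3-methoxy-2-[(4-methoxybenzyl)oxy]phenyl}acetic acid
Conditions: NaBH4, NaOH, t-BuOH, 55 °C; then aq. HCl
Reagents that add atoms: sodium hydroxide ([Na+].[OH-])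
Why: reductive Jocic reaction, in which the alkoxide closes to a gem-dichloroepoxide, hydride opens it at the benzylic carbon and the resulting acid chloride is hydrolysed, so the aldehyde carbon ends as the CH2 of a one-carbon-homologated arylacetic acid while the aryl bromide and both ethers stay untouched.

Step 4
Reactants: 4 2-{5-bromo-3-methoxy-2-[(4-methoxybenzyl)oxy]phenyl}acetic acid; 5 (S)-4-benzyloxazolidin-2-one
Product: 7 (S)-4-benzyl-3-(2-{5-bromo-3-methoxy-2-[(4-methoxybenzyl)oxy]phenyl}acetyl)oxazolidin-2-one, via mixed pivalic anhydride 6 (not isolated)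
Conditions: PivCl, Et3N, THF, −20 °C; then 5, LiCl, rt
Reagents that add atoms: none
Why: N-acylation of the Evans auxiliary through the mixed anhydride, which is attacked at the less hindered arylacetyl carbonyl; this imide is the common precursor of rings B and C.

Step 5
Reactants: 7 (S)-4-benzyl-3-(2-{5-bromo-3-methoxy-2-[(4-methoxybenzyl)oxy]phenyl}acetyl)oxazolidin-2-one; 8 4-(benzyloxy)-3-methoxybenzaldehyde
Product: 9 (S)-4-benzyl-3-[(2S,3S)-3-[4-(benzyloxy)-3-methoxyphenyl]-2-{5-bromo-3-methoxy-2-[(4-methoxybenzyl)oxy]phenyl}-3-hydroxypropanoyl]oxazolidin-2-one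
Conditions: Bu2BOTf, i-Pr2NEt, CH2Cl2, 0 °C; then 8, −78 to 0 °C; pH 7 buffer, MeOH, 30% H2O2
Reagents that add atoms: none
Why: Evans syn-aldol reaction through the Z-dibutylboron enolate and a chair Zimmerman–Traxler transition state, in which the auxiliary sets C2 as S and the closed transition state sets C3 syn to it (3S).

Step 6
Reactants: 9 (S)-4-benzyl-3-[(2S,3S)-3-[4-(benzyloxy)-3-methoxyphenyl]-2-{5-bromo-3-methoxy-2-[(4-methoxybenzyl)oxy]phenyl}-3-hydroxypropanoyl]oxazolidin-2-one
Product: 10 (1S,2R)-1-[4-(benzyloxy)-3-methoxyphenyl]-2-{5-bromo-3-methoxy-2-[(4-methoxybenzyl)oxy]phenyl}propane-1,3-diol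
Conditions: LiBH4, MeOH (1 equiv), THF, 0 °C
Reagents that add atoms: none
Why: reductive cleavage of the N-acyl oxazolidinone to the primary alcohol with recovery of the auxiliary; no stereocentre is touched (the descriptor at C2 changes only through the priority rules).

Step 7
Reactants: 10 (1S,2R)-1-[4-(benzyloxy)-3-methoxyphenyl]-2-{5-bromo-3-methoxy-2-[(4-methoxybenzyl)oxy]phenyl}propane-1,3-diol
Product: 11 {(2S,3R)-2-[4-(benzyloxy)-3-methoxyphenyl]-5-bromo-7-methoxy-2,3-dihydro-1-benzofuran-3-yl}methanol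
Conditions: TFA, anisole, CH2Cl2, 0 °C
Reagents that add atoms: none
Why: acidolysis of the PMB ether frees the ring-C phenol and the p-benzyloxybenzylic alcohol ionises, so the phenol closes the furan ring in an SN1-type 5-exo cyclisation that should give the 2,3-trans product, because the C3 centre from the aldol directs the aryl group at C2 anti to the CH2OH group (2S,3R).

Step 8
Reactants: 11 {(2S,3R)-2-[4-(benzyloxy)-3-methoxyphenyl]-5-bromo-7-methoxy-2,3-dihydro-1-benzofuran-3-yl}methanol
Product: 12 {[(2S,3R)-2-[4-(benzyloxy)-3-methoxyphenyl]-5-bromo-7-methoxy-2,3-dihydro-1-benzofuran-3-yl]methoxy}(tert-butyl)dimethylsilane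
Conditions: TBSCl, imidazole, DMF, rt
Reagents that add atoms: tert-butyldimethylsilyl chloride (CC(C)(C)[Si](C)(C)Cl)
Why: standard silylation of the primary alcohol, needed for the organozinc coupling, the peracid oxidation and the enolate alkylation.

Step 9
Reactants: 12 {[(2S,3R)-2-[4-(benzyloxy)-3-methoxyphenyl]-5-bromo-7-methoxy-2,3-dihydro-1-benzofuran-3-yl]methoxy}(tert-butyl)dimethylsilane; 13 3-(bromomethyl)cyclobutan-1-one
Product: 15 3-({(2S,3R)-2-[4-(benzyloxy)-3-methoxyphenyl]-3-{[(tert-butyldimethylsilyl)oxy]methyl}-7-methoxy-2,3-dihydro-1-benzofuran-5-yl}methyl)cyclobutan-1-one, via [(3-oxocyclobutyl)methyl]zinc bromide 14 (not isolated)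
Conditions: 13, Zn dust (activated with 1,2-dibromoethane and TMSCl), LiCl, THF, 50 °C; then 12, Pd(OAc)2 (2 mol%), SPhos (4 mol%), THF, 40 °C
Reagents that add atoms: none
Why: Negishi sp3–sp2 cross-coupling, in which LiCl-promoted zinc insertion gives a ketone-tolerant primary alkylzinc bromide that transmetalates to the arylpalladium bromide formed by oxidative addition of 12 to zerovalent palladium; no stereocentre is formed and the cyclobutane carbon bearing the new CH2 stays non-stereogenic.

Step 10
Reactants: 15 3-({(2S,3R)-2-[4-(benzyloxy)-3-methoxyphenyl]-3-{[(tert-butyldimethylsilyl)oxy]methyl}-7-methoxy-2,3-dihydro-1-benzofuran-5-yl}methyl)cyclobutan-1-one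
Product: 16 (4R)-4-({(2S,3R)-2-[4-(benzyloxy)-3-methoxyphenyl]-3-{[(tert-butyldimethylsilyl)oxy]methyl}-7-methoxy-2,3-dihydro-1-benzofuran-5-yl}methyl)oxolan-2-one
Conditions: Sc(OTf)3 (10 mol%), chiral N,N'-dioxide ligand PiPr2 (from pipecolic acid 2,6-diisopropylanilide, three-carbon linker; 10 mol%, antipode giving (4R)-16), m-CPBA, EtOAc, −20 °C
Reagents that add atoms: 3-chloroperoxybenzoic acid (OOC(=O)c1cccc(Cl)c1)
Why: Catalytic asymmetric Baeyer–Villiger oxidation as a desymmetrisation: the scandium complex binds the strained ketone, the peracid adds to the carbonyl carbon to give the Criegee adduct, and one of the two CH2 groups flanking the carbonyl migrates with its electron pair from carbon to the proximal peroxide oxygen as m-chlorobenzoate leaves, so that the new ring oxygen is bonded to that CH2 and to the carbonyl carbon. The closest known reaction type is the metal- or Brønsted-acid-catalysed enantioselective Baeyer–Villiger oxidation of 3-aryl- and 3-benzylcyclobutanones to β-substituted γ-butyrolactones. The five-membered lactone is closed by ring expansion, that is by oxygen insertion through a 1,2-shift into the four-membered ring, and not by an exo or endo cyclisation. The only new stereocentre, C4 of the lactone, arises because the two CH2 groups that can migrate are enantiotopic within the ring (diastereotopic in 15), and the chiral ligand sphere decides which of them lies antiperiplanar to the O–O bond; the distant (2S,3R) centres are not expected to bias the outcome. The step needs this group selectivity and chemoselectivity for the ketone; the latter is secured by ring strain, since a cyclobutanone reacts with peracid far faster than aryl ethers, the benzyl ether or the silyl ether, and there is no other carbonyl group or alkene.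

Step 11
Reactants: 7 (S)-4-benzyl-3-(2-{5-bromo-3-methoxy-2-[(4-methoxybenzyl)oxy]phenyl}acetyl)oxazolidin-2-one; 8 4-(benzyloxy)-3-methoxybenzaldehyde
Product: 18 (S)-4-benzyl-3-[(2R,3S)-3-[4-(benzyloxy)-3-methoxyphenyl]-2-{5-bromo-3-methoxy-2-[(4-methoxybenzyl)oxy]phenyl}-3-hydroxypropanoyl]oxazolidin-2-one, via trimethylsilyl ether of the anti adduct 17 (not isolated)
Conditions: MgCl2 (20 mol%), Et3N, TMSCl, EtOAc, rt; then 1 M HCl, THF, 0 °C
Reagents that add atoms: none
Why: magnesium halide-catalysed Evans anti-aldol reaction, in which the chelated Z-magnesium enolate adds through a boat transition state on the face opposite to the benzyl group of the auxiliary (2R) with anti relative configuration (3S), and silylation of the aldolate makes the addition irreversible.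

Step 12
Reactants: 18 (S)-4-benzyl-3-[(2R,3S)-3-[4-(benzyloxy)-3-methoxyphenyl]-2-{5-bromo-3-methoxy-2-[(4-methoxybenzyl)oxy]phenyl}-3-hydroxypropanoyl]oxazolidin-2-one
Product: 19 (1S,2S)-1-[4-(benzyloxy)-3-methoxyphenyl]-2-{5-bromo-3-methoxy-2-[(4-methoxybenzyl)oxy]phenyl}propane-1,3-diol
Conditions: LiBH4, MeOH (1 equiv), THF, 0 °C
Reagents that add atoms: none
Why: reductive cleavage of the imide to the anti-1,3-diol with recovery of the auxiliary; both stereocentres are kept.

Step 13
Reactants: 19 (1S,2S)-1-[4-(benzyloxy)-3-methoxyphenyl]-2-{5-bromo-3-methoxy-2-[(4-methoxybenzyl)oxy]phenyl}propane-1,3-diol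
Product: 20 (1S,2S)-1-[4-(benzyloxy)-3-methoxyphenyl]-2-{5-bromo-3-methoxy-2-[(4-methoxybenzyl)oxy]phenyl}-1,3-bis[(tert-butyldimethylsilyl)oxy]propane
Conditions: TBSOTf, 2,6-lutidine, CH2Cl2, 0 °C
Reagents that add atoms: tert-butyldimethylsilyl triflate (CC(C)(C)[Si](C)(C)OS(=O)(=O)C(F)(F)F)
Why: silylation of the primary and the hindered benzylic alcohol with the reactive silyl triflate under non-acidic conditions, so the ionisable benzylic centre is not epimerised.

Step 14
Reactants: 20 (1S,2S)-1-[4-(benzyloxy)-3-methoxyphenyl]-2-{5-bromo-3-methoxy-2-[(4-methoxybenzyl)oxy]phenyl}-1,3-bis[(tert-butyldimethylsilyl)oxy]propane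
Product: 21 {3-[(1S,2S)-1-[4-(benzyloxy)-3-methoxyphenyl]-1,3-bis[(tert-butyldimethylsilyl)oxy]propan-2-yl]-5-methoxy-4-[(4-methoxybenzyl)oxy]phenyl}methanol
Conditions: Bu3SnCH2OH, Pd(PPh3)4, 1,4-dioxane, 100 °C
Reagents that add atoms: (tributylstannyl)methanol (CCCC[Sn](CCCC)(CCCC)CO)
Why: Stille coupling that transfers the hydroxymethyl group to the aryl bromide under neutral conditions, which the silyl, benzyl and PMB ethers tolerate.

Step 15
Reactants: 21 {3-[(1S,2S)-1-[4-(benzyloxy)-3-methoxyphenyl]-1,3-bis[(tert-butyldimethylsilyl)oxy]propan-2-yl]-5-methoxy-4-[(4-methoxybenzyl)oxy]phenyl}methanol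
Product: 22 benzylic bromide of ring B: (1S,2S)-1-[4-(benzyloxy)-3-methoxyphenyl]-2-{5-(bromomethyl)-3-methoxy-2-[(4-methoxybenzyl)oxy]phenyl}-1,3-bis[(tert-butyldimethylsilyl)oxy]propane
Conditions: CBr4, PPh3, 2,6-lutidine (cat.), CH2Cl2, 0 °C; used without storage
Reagents that add atoms: carbon tetrabromide (BrC(Br)(Br)Br)
Why: Appel bromination of the primary benzylic alcohol under neutral conditions that leave the silyl ethers in place.

Step 16
Reactants: 16 (4R)-4-({(2S,3R)-2-[4-(benzyloxy)-3-methoxyphenyl]-3-{[(tert-butyldimethylsilyl)oxy]methyl}-7-methoxy-2,3-dihydro-1-benzofuran-5-yl}methyl)oxolan-2-one; 22 benzylic bromide of ring B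
Product: 23 fully protected (3R,4R)-lactone: (3R,4R)-3-{3-[(1S,2S)-1-[4-(benzyloxy)-3-methoxyphenyl]-1,3-bis[(tert-butyldimethylsilyl)oxy]propan-2-yl]-5-methoxy-4-[(4-methoxybenzyl)oxy]benzyl}-4-({(2S,3R)-2-[4-(benzyloxy)-3-methoxyphenyl]-3-{[(tert-butyldimethylsilyl)oxy]methyl}-7-methoxy-2,3-dihydro-1-benzofuran-5-yl}methyl)oxolan-2-one
Conditions: LiHMDS, THF, −78 °C; then 22, DMPU, −78 to −40 °C
Reagents that add atoms: none
Why: alkylation of the lactone lithium enolate with the benzylic bromide, which approaches the enolate face anti to the C4 substituent and should therefore give the 3,4-trans lactone (3R), as is usual for β-benzyl-γ-butyrolactones.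

Step 17
Reactants: 23 fully protected (3R,4R)-lactone
Product: 24 (3R,4R)-3-{3-[(1S,2S)-1-[4-(benzyloxy)-3-methoxyphenyl]-1,3-dihydroxypropan-2-yl]-5-methoxy-4-[(4-methoxybenzyl)oxy]benzyl}-4-({(2S,3R)-2-[4-(benzyloxy)-3-methoxyphenyl]-3-(hydroxymethyl)-7-methoxy-2,3-dihydro-1-benzofuran-5-yl}methyl)oxolan-2-one
Conditions: TBAF, AcOH, THF, rt
Reagents that add atoms: none
Why: fluoride cleavage of the three silyl ethers under buffered conditions while all phenols are still protected, so no quinone methide can form and the lactone is not opened.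

Step 18
Reactants: 24 (3R,4R)-lactone triol with protected phenols
Product: 25 CNP0186558.2, (3R,4R)-3-{3-[(1S,2S)-1,3-dihydroxy-1-(4-hydroxy-3-methoxyphenyl)propan-2-yl]-4-hydroxy-5-methoxybenzyl}-4-{[(2S,3R)-2-(4-hydroxy-3-methoxyphenyl)-3-(hydroxymethyl)-7-methoxy-2,3-dihydro-1-benzofuran-5-yl]methyl}oxolan-2-one
Conditions: H2 (1 atm), 10% Pd/C, EtOAc/MeOH, rt, acid-free work-up
Reagents that add atoms: none
Why: hydrogenolysis of the two phenolic benzyl ethers and the phenolic PMB ether under neutral conditions, which should leave the secondary benzylic alcohol and the benzylic C–O bond of the dihydrobenzofuran intact and avoids the acid that would close the open diol unit to a second dihydrobenzofuran.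

**Compound list**

1 | 5-bromo-2-hydroxy-3-methoxybenzaldehyde | O=Cc1cc(Br)cc(OC)c1O | starting material
2 | 5-bromo-3-methoxy-2-[(4-methoxybenzyl)oxy]benzaldehyde | O=Cc1cc(Br)cc(OC)c1OCc1ccc(OC)cc1 | intermediate
3 | 1-{5-bromo-3-methoxy-2-[(4-methoxybenzyl)oxy]phenyl}-2,2,2-trichloroethan-1-ol (racemic) | OC(c1cc(Br)cc(OC)c1OCc1ccc(OC)cc1)C(Cl)(Cl)Cl | intermediate
4 | 2-{5-bromo-3-methoxy-2-[(4-methoxybenzyl)oxy]phenyl}acetic acid | OC(=O)Cc1cc(Br)cc(OC)c1OCc1ccc(OC)cc1 | intermediate
5 | (S)-4-benzyloxazolidin-2-one | O=C1N[C@@H](Cc2ccccc2)CO1 | starting material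
6 | mixed anhydride of 4 with pivalic acid (not isolated) | CC(C)(C)C(=O)OC(=O)Cc1cc(Br)cc(OC)c1OCc1ccc(OC)cc1 | intermediate
7 | (S)-4-benzyl-3-(2-{5-bromo-3-methoxy-2-[(4-methoxybenzyl)oxy]phenyl}acetyl)oxazolidin-2-one | O=C(Cc1cc(Br)cc(OC)c1OCc1ccc(OC)cc1)N1C(=O)OC[C@@H]1Cc1ccccc1 | intermediate
8 | 4-(benzyloxy)-3-methoxybenzaldehyde | O=Cc1ccc(OCc2ccccc2)c(OC)c1 | starting material
9 | syn-aldol adduct, (2S,3S) in the acyl chain, (S)-auxiliary | O=C([C@@H](c1cc(Br)cc(OC)c1OCc1ccc(OC)cc1)[C@H](O)c1ccc(OCc2ccccc2)c(OC)c1)N1C(=O)OC[C@@H]1Cc1ccccc1 | intermediate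
10 | (1S,2R)-1-[4-(benzyloxy)-3-methoxyphenyl]-2-{5-bromo-3-methoxy-2-[(4-methoxybenzyl)oxy]phenyl}propane-1,3-diol | OC[C@@H](c1cc(Br)cc(OC)c1OCc1ccc(OC)cc1)[C@H](O)c1ccc(OCc2ccccc2)c(OC)c1 | intermediate
11 | {(2S,3R)-2-[4-(benzyloxy)-3-methoxyphenyl]-5-bromo-7-methoxy-2,3-dihydro-1-benzofuran-3-yl}methanol (2,3-trans) | Brc1cc(OC)c2c(c1)[C@H](CO)[C@@H](c1ccc(OCc3ccccc3)c(OC)c1)O2 | intermediate
12 | tert-butyldimethylsilyl ether of 11 | Brc1cc(OC)c2c(c1)[C@H](CO[Si](C)(C)C(C)(C)C)[C@@H](c1ccc(OCc3ccccc3)c(OC)c1)O2 | intermediate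
13 | 3-(bromomethyl)cyclobutan-1-one | O=C1CC(CBr)C1 | starting material
14 | [(3-oxocyclobutyl)methyl]zinc bromide (not isolated) | O=C1CC(C[Zn]Br)C1 | intermediate
15 | 3-({(2S,3R)-2-[4-(benzyloxy)-3-methoxyphenyl]-3-{[(tert-butyldimethylsilyl)oxy]methyl}-7-methoxy-2,3-dihydro-1-benzofuran-5-yl}methyl)cyclobutan-1-one | O=C1CC(Cc2cc(OC)c3c(c2)[C@H](CO[Si](C)(C)C(C)(C)C)[C@@H](c2ccc(OCc4ccccc4)c(OC)c2)O3)C1 | intermediate
16 | (4R)-4-({(2S,3R)-2-[4-(benzyloxy)-3-methoxyphenyl]-3-{[(tert-butyldimethylsilyl)oxy]methyl}-7-methoxy-2,3-dihydro-1-benzofuran-5-yl}methyl)oxolan-2-one | O=C1C[C@@H](Cc2cc(OC)c3c(c2)[C@H](CO[Si](C)(C)C(C)(C)C)[C@@H](c2ccc(OCc4ccccc4)c(OC)c2)O3)CO1 | intermediate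
17 | trimethylsilyl ether of anti-aldol adduct 18 (not isolated) | O=C([C@H](c1cc(Br)cc(OC)c1OCc1ccc(OC)cc1)[C@H](O[Si](C)(C)C)c1ccc(OCc2ccccc2)c(OC)c1)N1C(=O)OC[C@@H]1Cc1ccccc1 | intermediate
18 | anti-aldol adduct, (2R,3S) in the acyl chain, (S)-auxiliary | O=C([C@H](c1cc(Br)cc(OC)c1OCc1ccc(OC)cc1)[C@H](O)c1ccc(OCc2ccccc2)c(OC)c1)N1C(=O)OC[C@@H]1Cc1ccccc1 | intermediate
19 | (1S,2S)-1-[4-(benzyloxy)-3-methoxyphenyl]-2-{5-bromo-3-methoxy-2-[(4-methoxybenzyl)oxy]phenyl}propane-1,3-diol | OC[C@H](c1cc(Br)cc(OC)c1OCc1ccc(OC)cc1)[C@H](O)c1ccc(OCc2ccccc2)c(OC)c1 | intermediate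
20 | bis(tert-butyldimethylsilyl) ether of 19 | CC(C)(C)[Si](C)(C)OC[C@H](c1cc(Br)cc(OC)c1OCc1ccc(OC)cc1)[C@H](O[Si](C)(C)C(C)(C)C)c1ccc(OCc2ccccc2)c(OC)c1 | intermediate
21 | benzylic alcohol of ring B (CH2OH in place of Br of 20) | CC(C)(C)[Si](C)(C)OC[C@H](c1cc(CO)cc(OC)c1OCc1ccc(OC)cc1)[C@H](O[Si](C)(C)C(C)(C)C)c1ccc(OCc2ccccc2)c(OC)c1 | intermediate
22 | benzylic bromide of ring B (CH2Br in place of CH2OH of 21) | CC(C)(C)[Si](C)(C)OC[C@H](c1cc(CBr)cc(OC)c1OCc1ccc(OC)cc1)[C@H](O[Si](C)(C)C(C)(C)C)c1ccc(OCc2ccccc2)c(OC)c1 | intermediate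
23 | fully protected (3R,4R)-lactone (three TBS ethers, two benzyl ethers, one PMB ether) | COc1cc([C@@H](O[Si](C)(C)C(C)(C)C)[C@H](CO[Si](C)(C)C(C)(C)C)c2cc(C[C@H]3C(=O)OC[C@@H]3Cc3cc(OC)c4c(c3)[C@H](CO[Si](C)(C)C(C)(C)C)[C@@H](c3ccc(OCc5ccccc5)c(OC)c3)O4)cc(OC)c2OCc2ccc(OC)cc2)ccc1OCc1ccccc1 | intermediate
24 | (3R,4R)-lactone triol with two benzyl ethers and one PMB ether | COc1cc([C@@H](O)[C@H](CO)c2cc(C[C@H]3C(=O)OC[C@@H]3Cc3cc(OC)c4c(c3)[C@H](CO)[C@@H](c3ccc(OCc5ccccc5)c(OC)c3)O4)cc(OC)c2OCc2ccc(OC)cc2)ccc1OCc1ccccc1 | intermediate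
25 | CNP0186558.2 | COc1cc([C@@H](O)[C@H](CO)c2cc(C[C@H]3C(=O)OC[C@@H]3Cc3cc(OC)c4c(c3)[C@H](CO)[C@@H](c3ccc(O)c(OC)c3)O4)cc(OC)c2O)ccc1O | target

**Count**

Total steps: 18. Longest linear sequence: 13 steps (steps 1 to 10, then 16 to 18). The ring-B branch (steps 11 to 15) starts from imide 7 and joins at step 16.

**Steps most likely to fail, with fallbacks**

Step 10 (key step). The catalyst may fail to tell the two CH2 groups of 15 apart, so that oxygen is inserted on both sides and both C4 epimers form; the Lewis acid may also be held by the many ether oxygens and lose activity. The fallback moves stereocontrol from the catalyst to a covalently bound chiral controller. It sets out from 15, which is ketalised with one enantiomer of anti-pentane-2,4-diol (PPTS, benzene, reflux with removal of water) to the spiro-ketal of 15 with anti-pentane-2,4-diol F1. F1 is then oxidised with m-CPBA in the presence of SnCl4 in CH2Cl2 at −100 °C. The Lewis acid opens the ketal to an oxocarbenium ion that carries the chiral alkoxide, the peracid adds to one face, and the same 1,2-shift forms the O1–C5 bond. Aqueous work-up releases the diol and the route is rejoined at lactone 16. The diol antipode is chosen by the same model test as the ligand.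

Step 9. Zinc insertion into 13 may be incomplete, the organozinc may be protonated at the acidic α-positions of another cyclobutanone molecule, or the strained ring may open at the organometallic stage, so that too little nucleophile reaches the palladium cycle. The fallback replaces the one-step coupling by the classical three-step construction of the cyclobutanone and sets out from 12. Stille allylation (allyltributylstannane, Pd(PPh3)4, toluene, 100 °C) should give the 5-allyl dihydrobenzofuran F2. A [2+2] cycloaddition with dichloroketene, generated from trichloroacetyl chloride and Zn–Cu couple in Et2O, should give the 2,2-dichlorocyclobutanone F3 as a mixture of epimers at the new ring carbon, which is of no consequence. Reductive dechlorination with Zn and NH4Cl in MeOH removes both chlorine atoms and comes back to the route at 15.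

Step 11. Addition of the stabilised arylacetyl enolate to the electron-rich aldehyde may be slow, retro-aldol equilibration may compete with silyl trapping, and the anti selectivity may erode. The fallback leaves the catalytic, silyl-trapped magnesium manifold for a stoichiometric two-metal aldol reaction through an open transition state. It sets out from 7 and 8: the dibutylboron enolate of 7 is preformed (Bu2BOTf, i-Pr2NEt, CH2Cl2) and added at −78 °C to 8 that has been precomplexed with Et2AlCl. The internally chelated boron enolate should react on the same enolate face and the bulky aluminium-bound aldehyde should favour the anti arrangement. The route is rejoined directly at 18; this fallback makes no new compound (F0).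

Further compounds
F1 | step 10 | spiro-ketal of 15 with anti-pentane-2,4-diol (one diol enantiomer, its stereocentres left unspecified in the SMILES) | CC1CC(C)OC2(CC(Cc3cc(OC)c4c(c3)[C@H](CO[Si](C)(C)C(C)(C)C)[C@@H](c3ccc(OCc5ccccc5)c(OC)c3)O4)C2)O1
F2 | step 9 | {[(2S,3R)-5-allyl-2-[4-(benzyloxy)-3-methoxyphenyl]-7-methoxy-2,3-dihydro-1-benzofuran-3-yl]methoxy}(tert-butyl)dimethylsilane | C=CCc1cc(OC)c2c(c1)[C@H](CO[Si](C)(C)C(C)(C)C)[C@@H](c1ccc(OCc3ccccc3)c(OC)c1)O2
F3 | step 9 | 2,2-dichloro-3-({(2S,3R)-2-[4-(benzyloxy)-3-methoxyphenyl]-3-{[(tert-butyldimethylsilyl)oxy]methyl}-7-methoxy-2,3-dihydro-1-benzofuran-5-yl}methyl)cyclobutan-1-one (epimers at cyclobutane C3) | O=C1CC(Cc2cc(OC)c3c(c2)[C@H](CO[Si](C)(C)C(C)(C)C)[C@@H](c2ccc(OCc4ccccc4)c(OC)c2)O3)C1(Cl)Cl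
F0 | step 11 | none | none
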